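## Retrosynthetic overview

- Rings: A = benzo ring of the dihydrobenzofuran, B = dihydrofuran ring, C = 4-hydroxy-3-methoxyphenyl ring on C2. The last skeletal bond, C5 (ring A)–CH=, is made by a one-pot iridium-catalysed C–H borylation/Suzuki–Miyaura coupling that joins the complete, halogen-free (2S,3R)-dihydrobenzofuran mono-ester with (E)-3-iodoallyl 4-(triisopropylsilyloxy)benzoate; only a global desilylation follows.
- Enabling feature: ring A is substituted at C3a, C7 and C7a, so C5–H is the only aromatic C–H of the whole substrate flanked by two C–H positions (C4–H and C6–H). Every C–H of ring C and of the para-disubstituted benzoate ring is ortho to a substituent, so sterically governed borylation has a single site.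
- Ring B is the only ring that is built (rings A and C are bought as 2-allyl-6-methoxyphenol and vanillin): an Evans syn-aldol sets C3, then debenzylation and acid-mediated 5-exo closure of the ring A phenol onto the benzylic cation set C2 trans to C3.
- Both ester arms derive from one acid, 4-(triisopropylsilyloxy)benzoic acid; the vinyl iodide arm comes from its propargyl ester by hydrozirconation–iodination.

Key step: step 12

## Route

Step 1
Reactants: 1 2-allyl-6-methoxyphenol
Product: 2 1-allyl-2-(benzyloxy)-3-methoxybenzene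
Conditions: BnBr, K2CO3, DMF, rt
Reagents that add atoms: benzyl bromide, BrCc1ccccc1
Why: Williamson etherification of the phenoxide; the benzyl ether masks the ring A phenol through the enolate chemistry and is removed later by hydrogenolysis.

Step 2
Reactants: 2 1-allyl-2-(benzyloxy)-3-methoxybenzene
Product: 4 2-[2-(benzyloxy)-3-methoxyphenyl]acetic acid, via arylacetaldehyde 3 (not isolated)
Conditions: O3, CH2Cl2, −78 °C; PPh3, −78 °C → rt; then NaClO2, NaH2PO4, 2-methyl-2-butene, t-BuOH/H2O, rt
Reagents that add atoms: ozone, O=[O+][O-]; sodium chlorite, [Na+].[O-]Cl=O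
Why: Ozonolysis cleaves the terminal alkene faster than ozone attacks the dialkoxyarene at −78 °C, and Pinnick oxidation converts the sensitive arylacetaldehyde directly into the acid while the alkene scavenger protects the electron-rich ring from hypochlorite.

Step 3
Reactants: 4 2-[2-(benzyloxy)-3-methoxyphenyl]acetic acid; 5 (S)-4-benzyloxazolidin-2-one
Product: 7 (S)-4-benzyl-3-{2-[2-(benzyloxy)-3-methoxyphenyl]acetyl}oxazolidin-2-one, via mixed pivalic anhydride 6 (not isolated)
Conditions: PivCl, Et3N, THF, −20 °C; then 5, LiCl, → rt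
Reagents that add atoms: none
Why: N-acylation of the Evans auxiliary through the mixed pivalic anhydride, which is attacked at the less hindered arylacetyl carbonyl.

Step 4
Reactants: 8 vanillin
Product: 9 3-methoxy-4-(triisopropylsilyloxy)benzaldehyde
Conditions: TIPSCl, imidazole, DMF, rt
Reagents that add atoms: chlorotriisopropylsilane, CC(C)[Si](Cl)(C(C)C)C(C)C
Why: Imidazole-promoted silylation of the phenol; the bulky TIPS ether carries no aryl C–H and later shields the neighbouring C–H of ring C in the borylation.

Step 5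
Reactants: 7 (S)-4-benzyl-3-{2-[2-(benzyloxy)-3-methoxyphenyl]acetyl}oxazolidin-2-one; 9 3-methoxy-4-(triisopropylsilyloxy)benzaldehyde
Product: 11 (S)-4-benzyl-3-{(2S,3S)-2-[2-(benzyloxy)-3-methoxyphenyl]-3-hydroxy-3-[3-methoxy-4-(triisopropylsilyloxy)phenyl]propanoyl}oxazolidin-2-one, via dibutylboron Z-enolate 10 (not isolated)
Conditions: Bu2BOTf, iPr2NEt, CH2Cl2, 0 °C; then 9, −78 → 0 °C; pH 7 buffer, MeOH, H2O2, 0 °C
Reagents that add atoms: none
Why: Evans syn-aldol reaction in which the Z-boron enolate reacts through a Zimmerman–Traxler chair with the aldehyde on the enolate face remote from the auxiliary benzyl group, which should set the aryl-bearing α-centre (the later C3) and the syn carbinol as (2S,3S).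

Step 6
Reactants: 11 the syn-aldol adduct
Product: 12 (1S,2R)-2-[2-(benzyloxy)-3-methoxyphenyl]-1-[3-methoxy-4-(triisopropylsilyloxy)phenyl]propane-1,3-diol
Conditions: LiBH4, H2O (1 equiv), Et2O, 0 °C
Reagents that add atoms: none
Why: Reductive cleavage of the N-acyl oxazolidinone by hydride attack on the exocyclic carbonyl gives the primary alcohol without touching either stereocentre and releases the auxiliary for recovery.

Step 7
Reactants: 12 the benzyl-protected diol
Product: 14 {(2S,3R)-7-methoxy-2-[3-methoxy-4-(triisopropylsilyloxy)phenyl]-2,3-dihydrobenzofuran-3-yl}methanol, via phenol triol 13 (not isolated)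
Conditions: H2 (1 atm), Pd/C, EtOAc, rt; filter; then TsOH·H2O (cat.), CH2Cl2, 0 °C
Reagents that add atoms: none
Why: Hydrogenolysis frees the ring A phenol, and mild acid ionises the electron-rich benzylic alcohol to a quinone-methide-like cation that the phenol captures in a reversible 5-exo closure, in which the C3 stereocentre directs the aryl group anti to the CH2OH group (1,2-induction, thermodynamic trans), so C2 should be set as S whatever the carbinol configuration was.

Step 8
Reactants: 15 4-hydroxybenzoic acid
Product: 17 4-(triisopropylsilyloxy)benzoic acid, via silyl ester silyl ether 16 (not isolated)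
Conditions: TIPSCl (2.2 equiv), imidazole, DMF, rt; then AcOH/THF/H2O, rt
Reagents that add atoms: chlorotriisopropylsilane, CC(C)[Si](Cl)(C(C)C)C(C)C
Why: Exhaustive silylation followed by selective hydrolysis of the labile silyl ester leaves the aryl silyl ether and gives the one acid used for both ester arms.

Step 9
Reactants: 14 the dihydrobenzofuran alcohol; 17 4-(triisopropylsilyloxy)benzoic acid
Product: 18 {(2S,3R)-7-methoxy-2-[3-methoxy-4-(triisopropylsilyloxy)phenyl]-2,3-dihydrobenzofuran-3-yl}methyl 4-(triisopropylsilyloxy)benzoate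
Conditions: DCC, DMAP (cat.), CH2Cl2, 0 °C → rt
Reagents that add atoms: none
Why: Steglich esterification of the only free hydroxyl under neutral conditions that leave the silyl ethers and both stereocentres untouched.

Step 10
Reactants: 17 4-(triisopropylsilyloxy)benzoic acid; 19 propargyl alcohol
Product: 20 prop-2-yn-1-yl 4-(triisopropylsilyloxy)benzoate
Conditions: DCC, DMAP (cat.), CH2Cl2, 0 °C → rt
Reagents that add atoms: none
Why: Steglich esterification of an unhindered primary alcohol.

Step 11
Reactants: 20 prop-2-yn-1-yl 4-(triisopropylsilyloxy)benzoate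
Product: 22 (E)-3-iodoprop-2-en-1-yl 4-(triisopropylsilyloxy)benzoate, via E-vinylzirconocene chloride 21 (not isolated)
Conditions: Cp2Zr(H)Cl, THF, rt; then I2, 0 °C
Reagents that add atoms: iodine, [I][I]
Why: Hydrozirconation of the terminal alkyne is a syn addition that places zirconium on the terminal carbon and is much faster than reduction of the ester, and iodinolysis of the C–Zr bond proceeds with retention to give the E-vinyl iodide.

Step 12
Reactants: 18 the dihydrobenzofuran mono-ester; 22 (E)-3-iodoprop-2-en-1-yl 4-(triisopropylsilyloxy)benzoate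
Product: 24 tris-TIPS ether of quiquesetinerviusin A, via aryl pinacolboronate 23 (not isolated)
Conditions: [Ir(OMe)(cod)]2, dtbpy, B2pin2, THF, 80 °C; then 22, Pd(dppf)Cl2, aq. K3PO4, 40 °C
Reagents that add atoms: none
Why: A trivalent iridium tris(boryl) complex [Ir(dtbpy)(Bpin)3] cleaves the least hindered aromatic C–H bond and forms the C5–B bond, after which zerovalent palladium inserts into the C–I bond of 22 with retention of the E geometry, the boronate transmetalates under phosphate activation and reductive elimination forms the C5–CH= bond. The closest known reaction type is the one-pot iridium-catalysed aromatic C–H borylation/Suzuki–Miyaura coupling used for late-stage functionalisation of arenes. No ring is closed and no stereocentre is created; C2 and C3 are not acidic enough to epimerise in aqueous K3PO4, and the alkene geometry is inherited from 22. The step needs site selectivity among the ten aromatic C–H bonds of 18, and the substrate secures it sterically: C5–H alone has two C–H neighbours, whereas C4–H and C6–H of ring A, all three C–H of ring C and all four of the benzoate ring are ortho to a substituent, and the TIPS ethers add bulk without offering aryl C–H bonds of their own. It also needs chemoselectivity of palladium for the vinyl C–I bond over the allylic C–O bonds, which fast oxidative addition of a vinyl iodide at 40 °C with a bisphosphine ligand should provide.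

Step 13
Reactants: 24 tris-TIPS ether of quiquesetinerviusin A
Product: 25 quiquesetinerviusin A
Conditions: Bu4NF, AcOH, THF, 0 °C
Reagents that add atoms: none
Why: Fluoride cleaves the three aryl silyl ethers, and the acetic acid buffer protonates each phenoxide at once so that neither the benzoate esters nor the cinnamyl ester should be attacked.

## Compound list

1 | 2-allyl-6-methoxyphenol | COc1cccc(CC=C)c1O | starting material
2 | 1-allyl-2-(benzyloxy)-3-methoxybenzene | COc1cccc(CC=C)c1OCc1ccccc1 | intermediate
3 | 2-[2-(benzyloxy)-3-methoxyphenyl]acetaldehyde | COc1cccc(CC=O)c1OCc1ccccc1 | intermediate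
4 | 2-[2-(benzyloxy)-3-methoxyphenyl]acetic acid | COc1cccc(CC(=O)O)c1OCc1ccccc1 | intermediate
5 | (S)-4-benzyloxazolidin-2-one | O=C1N[C@@H](Cc2ccccc2)CO1 | starting material
6 | 2-[2-(benzyloxy)-3-methoxyphenyl]acetic pivalic anhydride | COc1cccc(CC(=O)OC(=O)C(C)(C)C)c1OCc1ccccc1 | intermediate
7 | (S)-4-benzyl-3-{2-[2-(benzyloxy)-3-methoxyphenyl]acetyl}oxazolidin-2-one | COc1cccc(CC(=O)N2C(=O)OC[C@@H]2Cc2ccccc2)c1OCc1ccccc1 | intermediate
8 | vanillin | COc1cc(C=O)ccc1O | starting material
9 | 3-methoxy-4-(triisopropylsilyloxy)benzaldehyde | COc1cc(C=O)ccc1O[Si](C(C)C)(C(C)C)C(C)C | intermediate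
10 | dibutylboron (Z)-enolate of 7 | CCCCB(CCCC)O/C(=C\c1cccc(OC)c1OCc1ccccc1)N1C(=O)OC[C@@H]1Cc1ccccc1 | intermediate
11 | (S)-4-benzyl-3-{(2S,3S)-2-[2-(benzyloxy)-3-methoxyphenyl]-3-hydroxy-3-[3-methoxy-4-(triisopropylsilyloxy)phenyl]propanoyl}oxazolidin-2-one | O=C([C@@H](c1cccc(OC)c1OCc1ccccc1)[C@H](O)c1ccc(O[Si](C(C)C)(C(C)C)C(C)C)c(OC)c1)N1C(=O)OC[C@@H]1Cc1ccccc1 | intermediate
12 | (1S,2R)-2-[2-(benzyloxy)-3-methoxyphenyl]-1-[3-methoxy-4-(triisopropylsilyloxy)phenyl]propane-1,3-diol | OC[C@@H](c1cccc(OC)c1OCc1ccccc1)[C@H](O)c1ccc(O[Si](C(C)C)(C(C)C)C(C)C)c(OC)c1 | intermediate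
13 | (1S,2R)-2-(2-hydroxy-3-methoxyphenyl)-1-[3-methoxy-4-(triisopropylsilyloxy)phenyl]propane-1,3-diol | OC[C@@H](c1cccc(OC)c1O)[C@H](O)c1ccc(O[Si](C(C)C)(C(C)C)C(C)C)c(OC)c1 | intermediate
14 | {(2S,3R)-7-methoxy-2-[3-methoxy-4-(triisopropylsilyloxy)phenyl]-2,3-dihydrobenzofuran-3-yl}methanol | COc1cc([C@H]2Oc3c(OC)cccc3[C@@H]2CO)ccc1O[Si](C(C)C)(C(C)C)C(C)C | intermediate
15 | 4-hydroxybenzoic acid | OC(=O)c1ccc(O)cc1 | starting material
16 | triisopropylsilyl 4-(triisopropylsilyloxy)benzoate | CC(C)[Si](OC(=O)c1ccc(O[Si](C(C)C)(C(C)C)C(C)C)cc1)(C(C)C)C(C)C | intermediate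
17 | 4-(triisopropylsilyloxy)benzoic acid | OC(=O)c1ccc(O[Si](C(C)C)(C(C)C)C(C)C)cc1 | intermediate
18 | {(2S,3R)-7-methoxy-2-[3-methoxy-4-(triisopropylsilyloxy)phenyl]-2,3-dihydrobenzofuran-3-yl}methyl 4-(triisopropylsilyloxy)benzoate | COc1cc([C@H]2Oc3c(OC)cccc3[C@@H]2COC(=O)c2ccc(O[Si](C(C)C)(C(C)C)C(C)C)cc2)ccc1O[Si](C(C)C)(C(C)C)C(C)C | intermediate
19 | propargyl alcohol | C#CCO | starting material
20 | prop-2-yn-1-yl 4-(triisopropylsilyloxy)benzoate | C#CCOC(=O)c1ccc(O[Si](C(C)C)(C(C)C)C(C)C)cc1 | intermediate
21 | (E)-vinylzirconocene chloride from 20 (Cp2Zr(Cl)–CH=CH–CH2O2CAr) | Cl[Zr](/C=C/COC(=O)c1ccc(O[Si](C(C)C)(C(C)C)C(C)C)cc1)(C1C=CC=C1)C1C=CC=C1 | intermediate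
22 | (E)-3-iodoprop-2-en-1-yl 4-(triisopropylsilyloxy)benzoate | I/C=C/COC(=O)c1ccc(O[Si](C(C)C)(C(C)C)C(C)C)cc1 | intermediate
23 | 5-(4,4,5,5-tetramethyl-1,3,2-dioxaborolan-2-yl) derivative of 18 | COc1cc([C@H]2Oc3c(OC)cc(B4OC(C)(C)C(C)(C)O4)cc3[C@@H]2COC(=O)c2ccc(O[Si](C(C)C)(C(C)C)C(C)C)cc2)ccc1O[Si](C(C)C)(C(C)C)C(C)C | intermediate
24 | tris-TIPS ether of quiquesetinerviusin A | COc1cc([C@H]2Oc3c(OC)cc(/C=C/COC(=O)c4ccc(O[Si](C(C)C)(C(C)C)C(C)C)cc4)cc3[C@@H]2COC(=O)c2ccc(O[Si](C(C)C)(C(C)C)C(C)C)cc2)ccc1O[Si](C(C)C)(C(C)C)C(C)C | intermediate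
25 | quiquesetinerviusin A | COc1cc([C@H]2Oc3c(OC)cc(/C=C/COC(=O)c4ccc(O)cc4)cc3[C@@H]2COC(=O)c2ccc(O)cc2)ccc1O | target

## Step count and risks

Total step count: 13. Longest linear sequence: 9 steps (steps 1, 2, 3, 5, 6, 7, 9, 12, 13).

**Step 12.** Once the vinyl iodide is consumed, zerovalent palladium may ionise an allylic benzoate (that of 22 or the cinnamyl ester of 24), and the π-allyl complex would then be captured by hydroxide or by the arylboronate. Slow borylation of the electron-rich ring A or protodeboronation of 23 in the aqueous base would lower conversion. Partial loss of aryl silyl ethers would be harmless, since step 13 removes them all. The fallback makes the carbon–carbon bond before the allylic ester exists. It sets out from 18: the borylation is run alone and 23 is isolated by filtration through silica. Propargyl alcohol 19 is converted by radical hydrostannation (Bu3SnH, AIBN, 80 °C) into (E)-3-(tributylstannyl)prop-2-en-1-ol F1, and iododestannylation (I2, CH2Cl2, 0 °C) gives (E)-3-iodoprop-2-en-1-ol F2, which has no leaving group. Suzuki–Miyaura coupling of 23 with F2 (Pd(dppf)Cl2, aq. K3PO4, THF, 40 °C) should give the free cinnamyl alcohol F3. Steglich esterification of F3 with acid 17 (DCC, DMAP, CH2Cl2) comes back to the route at 24.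

**Step 11.** Cp2Zr(H)Cl may reduce the benzoate ester in competition with the alkyne, and the γ-acyloxy vinylzirconium 21 may expel the carboxylate (1,4-elimination to allene) before iodine is added. The fallback sets out from 20 and uses a late-metal hydrometalation that tolerates esters. Platinum-catalysed hydrosilylation (Et3SiH, PtCl2/XPhos, THF, 60 °C) adds syn with silicon at the terminal carbon and should give (E)-3-(triethylsilyl)prop-2-en-1-yl 4-(triisopropylsilyloxy)benzoate F4. Ipso-iododesilylation with N-iodosuccinimide in hexafluoroisopropanol at 0 °C proceeds with retention and comes back to the route at 22.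

**Step 6.** Hydride may attack the endocyclic carbamate carbonyl of the hindered imide, opening the auxiliary instead of releasing it, and the basic medium may cause retro-aldol cleavage or epimerisation of the aryl-bearing α-centre. The fallback removes the auxiliary by solvolysis before any reduction. It sets out from 11: MeOMgBr (from MeMgBr and MeOH, CH2Cl2, 0 °C) should effect exocyclic methanolysis, assisted by the β-hydroxyl group, to give methyl (2S,3S)-2-[2-(benzyloxy)-3-methoxyphenyl]-3-hydroxy-3-[3-methoxy-4-(triisopropylsilyloxy)phenyl]propanoate F5. DIBAL-H (THF, −78 → 0 °C) reduces this unhindered ester and comes back to the route at 12.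

Further compounds

F1 | step 12 | (E)-3-(tributylstannyl)prop-2-en-1-ol | CCCC[Sn](CCCC)(CCCC)/C=C/CO
F2 | step 12 | (E)-3-iodoprop-2-en-1-ol | OC/C=C/I
F3 | step 12 | {(2S,3R)-5-[(E)-3-hydroxyprop-1-en-1-yl]-7-methoxy-2-[3-methoxy-4-(triisopropylsilyloxy)phenyl]-2,3-dihydrobenzofuran-3-yl}methyl 4-(triisopropylsilyloxy)benzoate | COc1cc([C@H]2Oc3c(OC)cc(/C=C/CO)cc3[C@@H]2COC(=O)c2ccc(O[Si](C(C)C)(C(C)C)C(C)C)cc2)ccc1O[Si](C(C)C)(C(C)C)C(C)C
F4 | step 11 | (E)-3-(triethylsilyl)prop-2-en-1-yl 4-(triisopropylsilyloxy)benzoate | CC[Si](CC)(CC)/C=C/COC(=O)c1ccc(O[Si](C(C)C)(C(C)C)C(C)C)cc1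
F5 | step 6 | methyl (2S,3S)-2-[2-(benzyloxy)-3-methoxyphenyl]-3-hydroxy-3-[3-methoxy-4-(triisopropylsilyloxy)phenyl]propanoate | COC(=O)[C@@H](c1cccc(OC)c1OCc1ccccc1)[C@H](O)c1ccc(O[Si](C(C)C)(C(C)C)C(C)C)c(OC)c1
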